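The numbers in the tables come from a simulation for an exercise, and the scatter is random.

The vessel is stirred and holds substrate; reagent goes in as two portions 2.0 s apart, over well before the first reading at 12.0 s.

common to all: substrate 1.7 M

| run | reagent | remark | time |
|---|---|---|---|
| red | 0.94 M (in portions, 2) | run made earlier; portions every 2.0 s |  |
| teal | 2.5 M (in portions, 2) | run made earlier; portions every 2.0 s |  |
| alder | 0.800 M (in portions, 2) | the portions of reagent follow each other after 2.0 s, the first at the start | 3.0 min |
| maple | 1.50 M (in portions, 2) | the portions of reagent follow each other after 2.0 s, the first at the start | 3.0 min |
| cedar | 3.00 M (in portions, 2) | the portions of reagent follow each other after 2.0 s, the first at the start | 3.0 min |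

| run | time / s | target / % | substrate / % |
|---|---|---|---|
| red | 25.0 | 15.6 | 82.0 |
| red | 50.0 | 15.8 | 79.3 |
| red | 60.0 | 18.1 | 80.2 |
| red | 90.0 | 15.7 | 78.1 |
| teal | 12.0 | 24.7 | 71.9 |
| teal | 30.0 | 36.4 | 59.9 |
| teal | 60.0 | 34.7 | 58.2 |
| teal | 90.0 | 34.6 | 58.5 |

(readings scatter by 1 percentage point)

1. amount of target at the end, in percent of the substrate charged for alder, maple, cedar, in this order
2. the shape of the row from first to last (falls all the way / rises all the way / falls, then rises / hardly changes / rises, then falls)

- "hardly changes" means that all values lie within two and a half points (for a concentration: within two and a half percent of the largest)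

Start with the last red reading. At 90.0 s it holds target 15.7% beside substrate 78.1%, and reagent left by subtraction, one per target, is 0.673 M. By these amounts both partners are still present in the red run at that reading, so its level target is no limiting reagent at work. That leaves you two amounts to compare: [target] and the product [substrate][reagent].

Divide the first by the second. Red gives 0.299 /M and teal gives 0.309 /M, though the teal charge is 2.66 times the red one. Take their mean, 0.304 /M, as the plateau quotient, an apparent equilibrium constant read from the readings.

Now set that quotient equal to target over what substrate and reagent leave after forming it. Your balance gives 14.4% for alder, 24.7% for maple and 41.2% for cedar, rising all the way. Expect the end values somewhat below these estimates: at 90.0 s the teal readings already miss 6.9 percentage points of the balance, and 3.0 min is twice that last reading.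

The forecast gives 14%, 24% and 38%, its cedar value being lower than yours, with the shape rises all the way: “A saturating curve through the two points”.

The flask gives 13.2%, 22.3% and 35.8%, and the row rises all the way.

    reagent + other conformer → isomer of the product (k = 0.0260 /M/s)
    substrate + reagent ⇌ target (K = 0.340 /M, k = 0.0160 /M/s)
    substrate ⇌ other conformer (K = 0.0270, k = 0.0550 /s)

In alder, the making of target has half of its turnover to the asked time done by 0.136 min, earlier than the 0.737 min of the loss of substrate to other conformer, and target stands at 14.2% after 1.50 min against your 14.4% from 0.304 /M. In cedar, the same quotient gave 41.2% against 39.2% after 1.50 min, and by 3.00 min target has slipped to 35.8% while isomer of the product has reached 14.8%.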